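**Retrosynthetic overview**
1. The (2S)-flavanone is disconnected at C3–C4: ring C is closed last by an enantioselective rhodium-catalysed hydroacylation of an aryl 1-arylvinyl ether that carries an ortho formyl group, and the same step sets C2.
2. Enabling feature: C2 of ring C carries both the ring oxygen O1 and ring B, so C2=C3 can exist as a 1-arylvinyl ether of the ring A phenol, with its CH2 terminus (C3) placed to meet the formyl carbon (C4) on C4a, ortho to O1. In ring A the lavandulyl carbon C6 lies para to C8a–O1, so the ring A phenol is symmetric, its two positions ortho to O1 are equivalent, and no 6- versus 8-isomer problem arises.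
3. The vinyl ether comes from methylenation of an aryl ester made from a ring A bromophenol and a ring B benzoic acid; the bromide is the masked formyl group.
4. The (R)-lavandulyl unit is made by Evans deconjugative prenylation and joined to ring A by Negishi coupling at the carbon between two MOM ethers.
5. Order of rings: rings A and B are bought as phloroglucinol; ring C is the only ring formed (step 16); the MOM groups are then exchanged for silyl groups and removed with buffered fluoride.

Key step: step 16

Remark: flavanone numbering (O1, C2, C3, C4, C4a, C5–C8, C8a) is used; "lavandulyl" stands for 5-methyl-2-(prop-1-en-2-yl)hex-4-en-1-yl, which is (2S) in every arene-bound compound below.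
Assumption: step 16 is written for the enantiomer of DTBM-SEGPHOS that delivers the (2S) series.

**Route**

Step 1
Reactants: 1 (4R)-4-benzyl-1,3-oxazolidin-2-one; 2 3-methylbut-2-enoyl chloride
Product: 4 (4R)-4-benzyl-3-(3-methylbut-2-enoyl)-1,3-oxazolidin-2-one, via lithium oxazolidinide 3 (not isolated)
Conditions: n-BuLi, THF, −78 °C; then 2, −78 → 0 °C
Reagents that add atoms: none
Why: N-acylation of the lithiated Evans oxazolidinone by the acid chloride; the auxiliary centre is untouched, and any double-bond deconjugation is harmless because both isomers give the same dienolate in step 2.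

Step 2
Reactants: 4 (4R)-4-benzyl-3-(3-methylbut-2-enoyl)-1,3-oxazolidin-2-one; 5 1-bromo-3-methylbut-2-ene (prenyl bromide)
Product: 7 (4R)-4-benzyl-3-[(2R)-5-methyl-2-(prop-1-en-2-yl)hex-4-enoyl]-1,3-oxazolidin-2-one, via sodium dienolate 6 (not isolated)
Conditions: NaN(SiMe3)2, THF, −78 °C; then 5, −78 → −20 °C
Reagents that add atoms: none
Why: Evans deconjugative alkylation: γ-deprotonation gives the chelated (Z)-dienolate, which should be alkylated at the α-carbon (the kinetic site of alkali-metal dienolates) on the face opposite the benzyl group, setting the (R) side-chain centre.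

Step 3
Reactants: 7 (4R)-4-benzyl-3-[(2R)-5-methyl-2-(prop-1-en-2-yl)hex-4-enoyl]-1,3-oxazolidin-2-one
Product: 8 (2R)-5-methyl-2-(prop-1-en-2-yl)hex-4-en-1-ol [(R)-lavandulol]
Conditions: LiBH4, MeOH (1 equiv), THF, 0 °C
Reagents that add atoms: none
Why: reductive cleavage of the N-acyl oxazolidinone by LiBH4 should release the primary alcohol and the auxiliary; the alkenes are inert and the α-centre is not epimerised under these fast, weakly basic conditions.

Step 4
Reactants: 8 (2R)-5-methyl-2-(prop-1-en-2-yl)hex-4-en-1-ol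
Product: 9 (3R)-3-(iodomethyl)-2,6-dimethylhepta-1,5-diene [(R)-lavandulyl iodide]
Conditions: PPh3, I2, imidazole, CH2Cl2, 0 °C → rt
Reagents that add atoms: iodine, [I][I]
Why: Appel-type iodination substitutes the primary alcohol by SN2 at CH2, so the neighbouring stereocentre is not touched.

Step 5
Reactants: 10 phloroglucinol (benzene-1,3,5-triol)
Product: 11 3,5-bis(methoxymethoxy)phenol
Conditions: MOMCl (2.0 equiv), i-Pr2NEt, DMF, 0 °C → rt; chromatography
Reagents that add atoms: chloromethyl methyl ether (MOMCl), COCCl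
Why: Williamson-type O-alkylation with a limiting amount of MOMCl should give the bis-ether statistically, the mono- and tris-ethers being removed by chromatography.

Step 6
Reactants: 11 3,5-bis(methoxymethoxy)phenol
Product: 12 [3,5-bis(methoxymethoxy)phenoxy]tri(propan-2-yl)silane
Conditions: TIPSCl, imidazole, DMF, rt
Reagents that add atoms: chlorotri(propan-2-yl)silane (TIPSCl), CC(C)[Si](Cl)(C(C)C)C(C)C
Why: standard silylation of the remaining phenol; the bulky TIPS ether is stable to n-BuLi and, unlike MOM, does not direct metalation.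

Step 7
Reactants: 12 [3,5-bis(methoxymethoxy)phenoxy]tri(propan-2-yl)silane
Product: 14 [4-iodo-3,5-bis(methoxymethoxy)phenoxy]tri(propan-2-yl)silane, via aryllithium 13 (not isolated)
Conditions: n-BuLi, THF, 0 °C; then I2, −78 °C → rt
Reagents that add atoms: iodine, [I][I]
Why: directed ortho metalation: the position between the two MOM ethers is doubly activated and not shielded by the TIPS group, so lithiation and iodine quench should place iodine at the future C6.

Step 8
Reactants: 9 (3R)-3-(iodomethyl)-2,6-dimethylhepta-1,5-diene; 14 [4-iodo-3,5-bis(methoxymethoxy)phenoxy]tri(propan-2-yl)silane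
Product: 16 {3,5-bis(methoxymethoxy)-4-[(2S)-lavandulyl]phenoxy}tri(propan-2-yl)silane, via lavandulylzinc iodide 15 (not isolated)
Conditions: 9, Zn dust, LiCl, THF, 40 °C; then 14, Pd(OAc)2 (2 mol %), SPhos (4 mol %), THF, 50 °C
Reagents that add atoms: none
Why: Negishi sp3–sp2 cross-coupling: zinc insertion into the primary iodide and coupling with the doubly ortho-substituted aryl iodide on zerovalent palladium/SPhos should join side chain and ring A; the stereocentre is β to zinc and not involved, its descriptor becoming S only through the CIP priorities.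

Step 9
Reactants: 16 {3,5-bis(methoxymethoxy)-4-[(2S)-lavandulyl]phenoxy}tri(propan-2-yl)silane
Product: 17 3,5-bis(methoxymethoxy)-4-[(2S)-lavandulyl]phenol
Conditions: Bu4NF, AcOH, THF, 0 °C
Reagents that add atoms: none
Why: fluoride cleaves the aryl silyl ether, acetic acid buffers the phenoxide, and MOM ethers and alkenes are inert.

Step 10
Reactants: 17 3,5-bis(methoxymethoxy)-4-[(2S)-lavandulyl]phenol
Product: 18 2-bromo-3,5-bis(methoxymethoxy)-4-[(2S)-lavandulyl]phenol
Conditions: NBS (1.0 equiv), CH2Cl2, −78 °C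
Reagents that add atoms: N-bromosuccinimide (NBS), O=C1CCC(=O)N1Br
Why: electrophilic aromatic bromination of the very electron-rich phenol should outrun attack on the side-chain alkenes at −78 °C; the para position is blocked and the two ortho positions are equivalent, so only one regioisomer can form.

Step 11
Reactants: 10 phloroglucinol (benzene-1,3,5-triol)
Product: 19 1,3,5-tris(methoxymethoxy)benzene
Conditions: MOMCl (4 equiv), i-Pr2NEt, DMF, 0 °C → rt
Reagents that add atoms: chloromethyl methyl ether (MOMCl), COCCl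
Why: exhaustive Williamson-type MOM protection of the three phenols.

Step 12
Reactants: 19 1,3,5-tris(methoxymethoxy)benzene
Product: 21 2,4,6-tris(methoxymethoxy)benzoic acid, via aryllithium 20 (not isolated)
Conditions: n-BuLi, THF, 0 °C; then CO2 (g), −78 °C → rt; cold 0.5 M HCl to pH 3–4
Reagents that add atoms: carbon dioxide, O=C=O
Why: directed ortho metalation between two MOM ethers (all three ring positions are equivalent) followed by carboxylation of the aryllithium.

Step 13
Reactants: 18 2-bromo-3,5-bis(methoxymethoxy)-4-[(2S)-lavandulyl]phenol; 21 2,4,6-tris(methoxymethoxy)benzoic acid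
Product: 22 2-bromo-3,5-bis(methoxymethoxy)-4-[(2S)-lavandulyl]phenyl 2,4,6-tris(methoxymethoxy)benzoate
Conditions: DCC, DMAP (0.2 equiv), CH2Cl2, 0 °C → rt
Reagents that add atoms: none
Why: Steglich esterification acylates the only free phenol under neutral conditions that spare the MOM acetals.

Step 14
Reactants: 22 2-bromo-3,5-bis(methoxymethoxy)-4-[(2S)-lavandulyl]phenyl 2,4,6-tris(methoxymethoxy)benzoate
Product: 23 2-bromo-3,5-bis(methoxymethoxy)-4-[(2S)-lavandulyl]phenyl 1-[2,4,6-tris(methoxymethoxy)phenyl]ethenyl ether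
Conditions: Cp2TiMe2 (3 equiv), toluene/THF, 70 °C, dark; filtration through basic alumina
Reagents that add atoms: dimethyltitanocene (Cp2TiMe2), C[Ti](C)(C1C=CC=C1)C1C=CC=C1
Why: Petasis methylenation: thermally generated Cp2Ti=CH2 adds to the ester carbonyl and cycloreverts to the 1-arylvinyl aryl ether (the classic conversion of aryl benzoates into α-aryloxystyrenes); the medium is non-acidic, so MOM groups, aryl bromide and alkenes should survive, and the acid-labile product is isolated on basic alumina.

Step 15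
Reactants: 23 2-bromo-3,5-bis(methoxymethoxy)-4-[(2S)-lavandulyl]phenyl 1-[2,4,6-tris(methoxymethoxy)phenyl]ethenyl ether
Product: 25 2,4-bis(methoxymethoxy)-3-[(2S)-lavandulyl]-6-({1-[2,4,6-tris(methoxymethoxy)phenyl]ethenyl}oxy)benzaldehyde, via aryllithium 24 (not isolated)
Conditions: n-BuLi, THF, −78 °C; then DMF, −78 → 0 °C; H2O
Reagents that add atoms: N,N-dimethylformamide (DMF), CN(C)C=O
Why: bromine–lithium exchange at −78 °C should be faster than deprotonation of ring B or attack on the enol ether, and the aryllithium is formylated by DMF (Bouveault aldehyde synthesis); the non-acidic aqueous work-up keeps the enol ether intact.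

Step 16
Reactants: 25 2,4-bis(methoxymethoxy)-3-[(2S)-lavandulyl]-6-({1-[2,4,6-tris(methoxymethoxy)phenyl]ethenyl}oxy)benzaldehyde
Product: 26 (2S)-5,7-bis(methoxymethoxy)-6-[(2S)-lavandulyl]-2-[2,4,6-tris(methoxymethoxy)phenyl]-2,3-dihydro-4H-chromen-4-one
Conditions: [Rh(cod)Cl]2 (2.5 mol %), DTBM-SEGPHOS (5 mol %, as the single enantiomer that gives the (2S)-flavanone), NaB[3,5-(CF3)2C6H3]4 (5 mol %), THF, 60 °C
Reagents that add atoms: none
Why: Proposed new method: the cationic monovalent rhodium bisphosphine complex should add oxidatively into the formyl C–H bond of 25; the acyl hydride of trivalent rhodium then binds the tethered 1-arylvinyl ether and inserts it into Rh–H with hydride going to C2 and rhodium to the CH2 terminus C3, and C–C reductive elimination from the seven-membered acyl(alkyl)rhodacycle forms C3–C4 and releases 26. The closest known reaction type is the rhodium-catalysed enantioselective endo-hydroacylation of ortho-allylbenzaldehydes and 2-vinylbenzaldehydes bearing 1,1-disubstituted alkenes (to 3-substituted tetralones and indanones), carried over here to an oxygen-tethered enol ether. Ring C closes in the 6-endo-trig mode with respect to the vinyl ether. The only new stereocentre, C2, is set in the hydride-insertion step, where the chiral bisphosphine selects the enantiotopic alkene face (catalyst control; the remote side-chain centre should not interfere). The step needs 6-endo over 5-exo closure (which would give a 2-aryl-2-methylbenzofuran-3-one) and hydroacylation over decarbonylation: C2 is fully substituted and shielded by the doubly ortho-substituted ring B, the enol ether is polarised so that its nucleophilic CH2 binds rhodium while hydride goes to the oxocarbenium-like C2, and the ortho MOM ether can chelate and stabilise the acyl hydride. The lavandulyl alkenes cannot reach the acyl rhodium centre in a ring of workable size, and the reaction is a neutral isomerisation, so the MOM acetals and the new benzylic ether should survive.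

Step 17
Reactants: 26 (2S)-5,7-bis(methoxymethoxy)-6-[(2S)-lavandulyl]-2-[2,4,6-tris(methoxymethoxy)phenyl]-2,3-dihydro-4H-chromen-4-one
Product: 27 (2S)-5,7-bis(triethylsilyloxy)-6-[(2S)-lavandulyl]-2-[2,4,6-tris(triethylsilyloxy)phenyl]-2,3-dihydro-4H-chromen-4-one
Conditions: Et3SiOTf (10 equiv), 2,2'-bipyridyl (15 equiv), MeCN, 0 °C → rt; then H2O
Reagents that add atoms: triethylsilyl trifluoromethanesulfonate (Et3SiOTf), CC[Si](CC)(CC)OS(=O)(=O)C(F)(F)F
Why: silyl triflate/2,2'-bipyridyl exchange of aromatic MOM ethers for aryl silyl ethers: the bipyridyl-bound silyl cation activates each acetal and bipyridyl captures the methoxymethyl unit as a pyridinium salt, a buffered non-protic process that is intended to leave the acid-labile benzylic C2–O1 bond un-ionised and keeps the formaldehyde set free on work-up away from free phloroglucinol-type rings.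

Step 18
Reactants: 27 (2S)-5,7-bis(triethylsilyloxy)-6-[(2S)-lavandulyl]-2-[2,4,6-tris(triethylsilyloxy)phenyl]-2,3-dihydro-4H-chromen-4-one
Product: 28 (2S)-5,7-dihydroxy-6-[(2S)-5-methyl-2-(prop-1-en-2-yl)hex-4-en-1-yl]-2-(2,4,6-trihydroxyphenyl)-2,3-dihydro-4H-chromen-4-one (CNP0107340.1)
Conditions: Bu4NF (5.5 equiv), AcOH (6 equiv), THF, 0 °C
Reagents that add atoms: none
Why: acetic acid-buffered fluoride cleaves the aryl triethylsilyl ethers near neutrality, avoiding both the acid that would ionise C2–O1 and the base that would open the flavanone to its chalcone (loss of C2 configuration and possible reclosure through the other ortho hydroxyl).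

**Compound list**
1 | (4R)-4-benzyl-1,3-oxazolidin-2-one | O=C1N[C@H](Cc2ccccc2)CO1 | starting material
2 | 3-methylbut-2-enoyl chloride | CC(C)=CC(=O)Cl | starting material
3 | lithium (4R)-4-benzyl-2-oxo-1,3-oxazolidin-3-ide | [Li]N1[C@H](Cc2ccccc2)COC1=O | intermediate (not isolated)
4 | (4R)-4-benzyl-3-(3-methylbut-2-enoyl)-1,3-oxazolidin-2-one | CC(C)=CC(=O)N1[C@H](Cc2ccccc2)COC1=O | intermediate
5 | 1-bromo-3-methylbut-2-ene (prenyl bromide) | CC(C)=CCBr | starting material
6 | sodium (1Z)-1-[(4R)-4-benzyl-2-oxo-1,3-oxazolidin-3-yl]-3-methylbuta-1,3-dien-1-olate | C=C(C)/C=C(\O[Na])N1[C@H](Cc2ccccc2)COC1=O | intermediate (not isolated)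
7 | (4R)-4-benzyl-3-[(2R)-5-methyl-2-(prop-1-en-2-yl)hex-4-enoyl]-1,3-oxazolidin-2-one | C=C(C)[C@@H](CC=C(C)C)C(=O)N1[C@H](Cc2ccccc2)COC1=O | intermediate
8 | (2R)-5-methyl-2-(prop-1-en-2-yl)hex-4-en-1-ol, (R)-lavandulol | C=C(C)[C@@H](CC=C(C)C)CO | intermediate
9 | (3R)-3-(iodomethyl)-2,6-dimethylhepta-1,5-diene | C=C(C)[C@@H](CC=C(C)C)CI | intermediate
10 | phloroglucinol (benzene-1,3,5-triol) | Oc1cc(O)cc(O)c1 | starting material
11 | 3,5-bis(methoxymethoxy)phenol | COCOc1cc(O)cc(OCOC)c1 | intermediate
12 | [3,5-bis(methoxymethoxy)phenoxy]tri(propan-2-yl)silane | COCOc1cc(OCOC)cc(O[Si](C(C)C)(C(C)C)C(C)C)c1 | intermediate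
13 | {2,6-bis(methoxymethoxy)-4-[tri(propan-2-yl)silyloxy]phenyl}lithium | [Li]c1c(OCOC)cc(O[Si](C(C)C)(C(C)C)C(C)C)cc1OCOC | intermediate (not isolated)
14 | [4-iodo-3,5-bis(methoxymethoxy)phenoxy]tri(propan-2-yl)silane | COCOc1cc(O[Si](C(C)C)(C(C)C)C(C)C)cc(OCOC)c1I | intermediate
15 | [(2R)-5-methyl-2-(prop-1-en-2-yl)hex-4-en-1-yl]zinc iodide | C=C(C)[C@@H](CC=C(C)C)C[Zn]I | intermediate (not isolated)
16 | {3,5-bis(methoxymethoxy)-4-[(2S)-5-methyl-2-(prop-1-en-2-yl)hex-4-en-1-yl]phenoxy}tri(propan-2-yl)silane | C=C(C)[C@@H](CC=C(C)C)Cc1c(OCOC)cc(O[Si](C(C)C)(C(C)C)C(C)C)cc1OCOC | intermediate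
17 | 3,5-bis(methoxymethoxy)-4-[(2S)-5-methyl-2-(prop-1-en-2-yl)hex-4-en-1-yl]phenol | C=C(C)[C@@H](CC=C(C)C)Cc1c(OCOC)cc(O)cc1OCOC | intermediate
18 | 2-bromo-3,5-bis(methoxymethoxy)-4-[(2S)-5-methyl-2-(prop-1-en-2-yl)hex-4-en-1-yl]phenol | C=C(C)[C@@H](CC=C(C)C)Cc1c(OCOC)cc(O)c(Br)c1OCOC | intermediate
19 | 1,3,5-tris(methoxymethoxy)benzene | COCOc1cc(OCOC)cc(OCOC)c1 | intermediate
20 | [2,4,6-tris(methoxymethoxy)phenyl]lithium | [Li]c1c(OCOC)cc(OCOC)cc1OCOC | intermediate (not isolated)
21 | 2,4,6-tris(methoxymethoxy)benzoic acid | COCOc1cc(OCOC)c(C(=O)O)c(OCOC)c1 | intermediate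
22 | 2-bromo-3,5-bis(methoxymethoxy)-4-[(2S)-lavandulyl]phenyl 2,4,6-tris(methoxymethoxy)benzoate | C=C(C)[C@@H](CC=C(C)C)Cc1c(OCOC)cc(OC(=O)c2c(OCOC)cc(OCOC)cc2OCOC)c(Br)c1OCOC | intermediate
23 | 2-bromo-3,5-bis(methoxymethoxy)-4-[(2S)-lavandulyl]phenyl 1-[2,4,6-tris(methoxymethoxy)phenyl]ethenyl ether | C=C(C)[C@@H](CC=C(C)C)Cc1c(OCOC)cc(OC(=C)c2c(OCOC)cc(OCOC)cc2OCOC)c(Br)c1OCOC | intermediate
24 | aryllithium from 23 (lithium in place of bromine) | C=C(C)[C@@H](CC=C(C)C)Cc1c(OCOC)cc(OC(=C)c2c(OCOC)cc(OCOC)cc2OCOC)c([Li])c1OCOC | intermediate (not isolated)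
25 | 2,4-bis(methoxymethoxy)-3-[(2S)-lavandulyl]-6-({1-[2,4,6-tris(methoxymethoxy)phenyl]ethenyl}oxy)benzaldehyde | C=C(C)[C@@H](CC=C(C)C)Cc1c(OCOC)cc(OC(=C)c2c(OCOC)cc(OCOC)cc2OCOC)c(C=O)c1OCOC | intermediate
26 | (2S)-5,7-bis(methoxymethoxy)-6-[(2S)-lavandulyl]-2-[2,4,6-tris(methoxymethoxy)phenyl]-2,3-dihydro-4H-chromen-4-one | C=C(C)[C@@H](CC=C(C)C)Cc1c(OCOC)cc2c(c1OCOC)C(=O)C[C@@H](c1c(OCOC)cc(OCOC)cc1OCOC)O2 | intermediate
27 | (2S)-5,7-bis(triethylsilyloxy)-6-[(2S)-lavandulyl]-2-[2,4,6-tris(triethylsilyloxy)phenyl]-2,3-dihydro-4H-chromen-4-one | C=C(C)[C@@H](CC=C(C)C)Cc1c(O[Si](CC)(CC)CC)cc2c(c1O[Si](CC)(CC)CC)C(=O)C[C@@H](c1c(O[Si](CC)(CC)CC)cc(O[Si](CC)(CC)CC)cc1O[Si](CC)(CC)CC)O2 | intermediate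
28 | (2S)-5,7-dihydroxy-6-[(2S)-5-methyl-2-(prop-1-en-2-yl)hex-4-en-1-yl]-2-(2,4,6-trihydroxyphenyl)-2,3-dihydro-4H-chromen-4-one | C=C(C)[C@@H](CC=C(C)C)Cc1c(O)cc2c(c1O)C(=O)C[C@@H](c1c(O)cc(O)cc1O)O2 | target

**Step count and risks**
Total step count: 18. Longest linear sequence: 13 steps (steps 1–4, 8–10, 13–18).

Steps most likely to fail:

1. Step 16 (proposed new method). What may go wrong: insufficient discrimination of the alkene faces at the hindered enol ether, competing 5-exo closure, decarbonylation of the acyl rhodium hydride, or hydrolysis of the enol ether by adventitious acid. The fallback uses known chemistry and forms O1–C2 instead of C3–C4. It sets out from bromophenol 18: double lithiation (n-BuLi, 2.2 equiv, THF, −78 °C) and acylation with N-methoxy-N-methylacetamide should give 1-{6-hydroxy-2,4-bis(methoxymethoxy)-3-[(2S)-lavandulyl]phenyl}ethan-1-one F1. Claisen–Schmidt condensation (KOH, EtOH) with 2,4,6-tris(methoxymethoxy)benzaldehyde F2 (from 19 by lithiation as in step 12 and DMF quench) should give the (E)-2'-hydroxychalcone F3. Its single free phenol, the future O1, is then cyclised by the known catalytic asymmetric intramolecular oxa-Michael addition of 2'-hydroxychalcones (quinine- or quinidine-derived bifunctional thiourea chosen for the 2S sense, toluene, rt). The fallback comes back to the route at 26.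

2. Step 17. What may go wrong: ionisation of the benzylic C2–O1 bond by the silyl triflate (epimerisation at C2 or ring opening), or incomplete exchange at the hindered 5- and 2',6'-positions. The fallback moves the protecting-group exchange to before the stereocentre exists. It sets out from ester 22, which has no labile benzylic ether: the same Et3SiOTf/2,2'-bipyridyl exchange should give 2-bromo-3,5-bis(triethylsilyloxy)-4-[(2S)-lavandulyl]phenyl 2,4,6-tris(triethylsilyloxy)benzoate F4. Petasis methylenation as in step 14 gives the corresponding 1-arylethenyl ether F5. Bromine–magnesium exchange with i-PrMgCl·LiCl (THF, rt; an arylmagnesium is far less prone than an aryllithium to silyl migration from the ortho silyloxy group) and DMF give 2,4-bis(triethylsilyloxy)-3-[(2S)-lavandulyl]-6-({1-[2,4,6-tris(triethylsilyloxy)phenyl]ethenyl}oxy)benzaldehyde F6. Hydroacylation under the conditions of step 16 then comes back to the route at 27, so that only the buffered fluoride of step 18 follows the creation of C2.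

3. Step 14. What may go wrong: slow or incomplete methylenation of the doubly ortho-substituted ester carbonyl, or hydrolysis of the acid-labile enol ether during isolation. The fallback builds the vinyl ether by C–O bond formation instead of carbonyl olefination. It sets out from bromophenol 18 and from 19: 2,4,6-tris(methoxymethoxy)benzaldehyde F2 (made from 19 as in the first fallback) is homologated with the Ohira–Bestmann reagent (dimethyl (1-diazo-2-oxopropyl)phosphonate, K2CO3, MeOH) to 2-ethynyl-1,3,5-tris(methoxymethoxy)benzene F7. Gold-catalysed Markovnikov hydrophenoxylation of this electron-rich terminal alkyne with phenol 18 (Ph3PAuNTf2, 2 mol %, toluene, 40 °C) should give the 1-arylvinyl ether and comes back to the route at 23.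

**Further compounds**
F1 | step 16 | 1-{6-hydroxy-2,4-bis(methoxymethoxy)-3-[(2S)-lavandulyl]phenyl}ethan-1-one | C=C(C)[C@@H](CC=C(C)C)Cc1c(OCOC)cc(O)c(C(C)=O)c1OCOC
F2 | step 16 | 2,4,6-tris(methoxymethoxy)benzaldehyde | COCOc1cc(OCOC)c(C=O)c(OCOC)c1
F3 | step 16 | (2E)-1-{6-hydroxy-2,4-bis(methoxymethoxy)-3-[(2S)-lavandulyl]phenyl}-3-[2,4,6-tris(methoxymethoxy)phenyl]prop-2-en-1-one | C=C(C)[C@@H](CC=C(C)C)Cc1c(OCOC)cc(O)c(C(=O)/C=C/c2c(OCOC)cc(OCOC)cc2OCOC)c1OCOC
F4 | step 17 | 2-bromo-3,5-bis(triethylsilyloxy)-4-[(2S)-lavandulyl]phenyl 2,4,6-tris(triethylsilyloxy)benzoate | C=C(C)[C@@H](CC=C(C)C)Cc1c(O[Si](CC)(CC)CC)cc(OC(=O)c2c(O[Si](CC)(CC)CC)cc(O[Si](CC)(CC)CC)cc2O[Si](CC)(CC)CC)c(Br)c1O[Si](CC)(CC)CC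
F5 | step 17 | 2-bromo-3,5-bis(triethylsilyloxy)-4-[(2S)-lavandulyl]phenyl 1-[2,4,6-tris(triethylsilyloxy)phenyl]ethenyl ether | C=C(C)[C@@H](CC=C(C)C)Cc1c(O[Si](CC)(CC)CC)cc(OC(=C)c2c(O[Si](CC)(CC)CC)cc(O[Si](CC)(CC)CC)cc2O[Si](CC)(CC)CC)c(Br)c1O[Si](CC)(CC)CC
F6 | step 17 | 2,4-bis(triethylsilyloxy)-3-[(2S)-lavandulyl]-6-({1-[2,4,6-tris(triethylsilyloxy)phenyl]ethenyl}oxy)benzaldehyde | C=C(C)[C@@H](CC=C(C)C)Cc1c(O[Si](CC)(CC)CC)cc(OC(=C)c2c(O[Si](CC)(CC)CC)cc(O[Si](CC)(CC)CC)cc2O[Si](CC)(CC)CC)c(C=O)c1O[Si](CC)(CC)CC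
F7 | step 14 | 2-ethynyl-1,3,5-tris(methoxymethoxy)benzene | C#Cc1c(OCOC)cc(OCOC)cc1OCOC
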